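The easy step comes first: in the spring run, which is the flask asked about, the solid substrate reads 0.3% at 3.00 h while the target reads 50.2%; the target climbs to 61.5% by 5.00 h and after that creeps upward, to 62.6% at 6.00 h and 63.2% at 8.00 h.

| setting | spring | noon | flask |
|---|---|---|---|
| solid substrate | 0.50 M | 0.50 M | 0.50 M |
| precatalyst | 1 mM | 1 mM | 1.0 mM |
| temperature | 60 °C | 55 °C | 60 °C |
| remark | the very flask that is asked about, followed so far | run made earlier |  |
| time |  |  | 10 h |

- spring (time / h: target / %, solid substrate / %): 1.50: 23.6, 35.4; 3.00: 50.2, 0.3; 5.00: 61.5, 0; 6.00: 62.6, 0.2; 8.00: 63.2, 0.5
- noon (time / h: target / %, solid substrate / %): 1.50: 14.2, 39.9; 3.00: 35.1, 11.0; 5.00: 51.6, 0.6; 6.00: 56.0, 0; 8.00: 58.6, 0.2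

(standard deviation of a reading: 0.5 percentage points)

- Friday's: at 10 h take out 90% of the target then present, then wait 10 h
- Saturday's: at 10 h add precatalyst, 100% of the amount charged, then wait 10 h
- Wednesday's: change nothing and wait 10 h more
- Monday's: at 10 h raise the temperature by 25 K, then wait 10 h

- given per volume of solution although it is solid: solid substrate
- what is taken out of target is counted as made
- the analysis behind the earlier runs scatters by 0.5 percentage points, standard deviation
- steps that have been proposed: target + catalyst <-> isomer of the product + catalyst; precatalyst -> catalyst; starting material <-> target; solid substrate <-> starting material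
- at the start none of the solid substrate is in solution
- additions bring no volume worth counting

1. target, in percent of the solid substrate first charged, at 10 h
2. the remedy with the largest gain of target, or "none" below 2 percentage points (Friday's / Saturday's / Wednesday's / Monday's / none)
3. target present, with what was taken out counted in, in percent of the solid substrate first charged, after Friday's
4. target present, with what was taken out counted in, in percent of the solid substrate first charged, after Wednesday's

Two chemists read that creep differently. The first calls it a slow tail that keeps going. The last two spring readings rise by 0.6 percentage points in 2.00 h, so at that steady pace Wednesday's brings 3 points, which is more than the 2 points mark.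

The second says the target is closing on a level, a balance among forms in solution (thermodynamic control). She counts the gap half-life: the time in which the distance of the target from its level halves, counted once the solid has gone. Taking the last spring reading as the level, the gap falls from 1.7 points to 0.6 points in 1.00 h, which gives 0.666 h. That is a rough reading, since these gaps are not far above the scatter of 0.5 points.

From 8.00 h to 10 h she counts 3.00 halvings, so the next rise shrinks to 0.075 points and she commits to 63.3% at 10 h. A further 10 h is 15.0 halvings, so whatever is disturbed then has time to return.

The forecast takes her side, though its figure differs from her 63.3%: 63.4% now (62.3% to 64.5%), 63.5% after Wednesday's (61.5% to 65%), 84% after Friday's (76% to 88%), and Friday's as the best remedy. In its words, “Waiting or adding precatalyst therefore gains almost nothing”.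

The flask gives 63.5% at 10 h, 63.5% after Wednesday's and 84.4% after Friday's. Friday's has the largest gain, 21 points, against 8.1 points for Monday's. Wednesday's brings 0.054 points, less than the mark, so the slow tail loses.

    target + catalyst ⇌ isomer of the product + catalyst, rate k1*[catalyst]*[target] forward; the back reaction follows from the equilibrium constant (K = 0.370, k = 0.0810 /M/s, Ea = 43.0 kJ/mol, ΔH = −47.0 kJ/mol)
    precatalyst → catalyst (k = 1.10 × 10⁻⁴ /s, Ea = 96.0 kJ/mol)
    starting material ⇌ target (K = 4.90, k = 1.80 × 10⁻⁴ /s, Ea = 111 kJ/mol, ΔH = −13.0 kJ/mol)
    solid substrate ⇌ starting material, rate k4*(cs4 - [starting material]) while solid is left; crystals form when [starting material] > cs4 (solubility = 0.320 M, k = 3.30 × 10⁻⁴ /s)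
    (constants at 60 °C)

Friday's removes 57.1% and leaves 42.9%; over 15.0 halvings that pool returns to the share 63.5%, which makes 84.3%. The tail view has its place while solid remains: in the flask with 2.0 M of solid substrate, 40.9% is still solid at 10.0 h, the count has not begun, and target stands at 34.9%. This flask has come to rest: ten times the time moves target by 0.054 points, and isomer of the product from 23.3% to 23.5%.

The earlier runs and the new flask are simulated for an exercise; noise was put on by code.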